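**Retrosynthetic overview**
1. The C2-symmetric sulfide is cut at both C2–S bonds into two molecules of the (5S,11R)-5-hydroxy-4-oxo-2E-en-11-olide and H2S (double thia-Michael, C2 set by the macrocycle).
2. The enone comes from dehydration of a 2-hydroxy-4-ketone, itself the N–O hydrogenolysis product of a bridged 2-isoxazoline.
3. Key step: intramolecular nitrile oxide–acrylate [3+2] cycloaddition forms the C3–C4 bond and closes the twelve-membered lactone and the isoxazoline together. This is the only ring-forming event; the isoxazoline is then opened.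
4. The open-chain oxime acrylate comes from a C9 chain made by acetylide alkylation: L-malic-acid-derived (S)-butanetriol acetonide iodide (C4–C7, carries C5) plus (R)-pent-4-yn-2-ol from (R)-propylene oxide (C8–C12, carries C11).

Assumption: positions are given in macrolide numbering (C1 = lactone carbonyl, C11 = methyl-bearing carbinol carbon); the target is read as the sulfide with 2S,5S,11R in each half, and 1 and 3 are bought as single enantiomers.

**Route**

Step 1
Reactants: 1 (S)-2-(2,2-dimethyl-1,3-dioxolan-4-yl)ethan-1-ol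
Product: 2 (S)-4-(2-iodoethyl)-2,2-dimethyl-1,3-dioxolane
Conditions: I2, PPh3, imidazole, CH2Cl2, 0 °C → rt
Reagents that add atoms: iodine, II
Why: Appel-type iodination is an SN2 displacement at an achiral primary carbon, the imidazole buffer spares the acetonide, and the dioxolane stereocentre (future C5) is untouched.

Step 2
Reactants: 3 (R)-2-methyloxirane
Product: 4 (R)-pent-4-yn-2-ol
Conditions: LiC≡CH·H2NCH2CH2NH2, DMSO, 0 °C → rt; H2O
Reagents that add atoms: lithium acetylide–ethylenediamine complex, [Li]C#C.NCCN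
Why: Acetylide opening of the epoxide by SN2 at the unsubstituted CH2 leaves the bought carbinol centre (future C11, R) intact.

Step 3
Reactants: 4 (R)-pent-4-yn-2-ol; 2 (S)-4-(2-iodoethyl)-2,2-dimethyl-1,3-dioxolane
Product: 6 (2R)-7-[(4S)-2,2-dimethyl-1,3-dioxolan-4-yl]hept-4-yn-2-ol, via dilithio dianion 5 (not isolated)
Conditions: n-BuLi (2.1 equiv), THF, −78 → −20 °C; then DMPU, 2, −78 °C → rt; H2O
Reagents that add atoms: none
Why: Acetylide alkylation, in which the C,O-dilithio species reacts at its far more nucleophilic sp carbon with the primary iodide (SN2), joins C7–C8 without touching either stereocentre.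

Step 4
Reactants: 6 (2R)-7-[(4S)-2,2-dimethyl-1,3-dioxolan-4-yl]hept-4-yn-2-ol
Product: 7 (2R)-7-[(4S)-2,2-dimethyl-1,3-dioxolan-4-yl]heptan-2-ol
Conditions: H2 (1 atm), 10% Pd/C, EtOAc, rt
Reagents that add atoms: none
Why: Heterogeneous catalytic hydrogenation saturates the alkyne to the C6–C10 pentamethylene chain in neutral EtOAc, before any acrylate is present, and leaves the acetonide and both stereocentres alone.

Step 5
Reactants: 7 (2R)-7-[(4S)-2,2-dimethyl-1,3-dioxolan-4-yl]heptan-2-ol
Product: 8 (2R)-7-[(4S)-2,2-dimethyl-1,3-dioxolan-4-yl]heptan-2-yl prop-2-enoate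
Conditions: CH2=CHCOCl, Et3N, DMAP (cat.), CH2Cl2, 0 °C
Reagents that add atoms: acryloyl chloride, C=CC(=O)Cl
Why: O-Acylation with the acid chloride (nucleophilic acyl substitution) installs the dipolarophile with retention at C11 because the C–O bond is not broken.

Step 6
Reactants: 8 (2R)-7-[(4S)-2,2-dimethyl-1,3-dioxolan-4-yl]heptan-2-yl prop-2-enoate
Product: 9 (2R,8S)-8,9-dihydroxynonan-2-yl prop-2-enoate
Conditions: AcOH/H2O (4:1), 40 °C
Reagents that add atoms: none
Why: Acid-catalysed acetal hydrolysis frees the 1,2-diol while the acrylate ester is stable to aqueous acetic acid.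

Step 7
Reactants: 9 (2R,8S)-8,9-dihydroxynonan-2-yl prop-2-enoate
Product: 10 (2R,8S)-8,9-bis(triethylsilyloxy)nonan-2-yl prop-2-enoate
Conditions: Et3SiCl (2.5 equiv), imidazole, CH2Cl2, 0 °C → rt
Reagents that add atoms: chlorotriethylsilane, CC[Si](Cl)(CC)CC
Why: Silyl ether formation at both hydroxyls protects the future C5–OH and gives a primary/secondary pair of triethylsilyl ethers that the next step can tell apart.

Step 8
Reactants: 10 (2R,8S)-8,9-bis(triethylsilyloxy)nonan-2-yl prop-2-enoate
Product: 12 (2R,8S)-9-oxo-8-(triethylsilyloxy)nonan-2-yl prop-2-enoate, via alkoxysulfonium chloride 11 (not isolated)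
Conditions: (COCl)2, DMSO, CH2Cl2, −78 → −40 °C; then Et3N, −78 → −20 °C
Reagents that add atoms: none
Why: Swern oxidation applied to the bis-silyl ether works because activated DMSO displaces only the unhindered primary triethylsilyl group, and Et3N collapses the alkoxysulfonium salt to the aldehyde cold enough that the α-silyloxy centre is not epimerised and the secondary silyl ether survives.

Step 9
Reactants: 12 (2R,8S)-9-oxo-8-(triethylsilyloxy)nonan-2-yl prop-2-enoate
Product: 13 (2R,8S)-9-(hydroxyimino)-8-(triethylsilyloxy)nonan-2-yl prop-2-enoate (E/Z mixture)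
Conditions: NH2OH·HCl (1.1 equiv), pyridine, EtOH, 0 °C → rt
Reagents that add atoms: hydroxylamine hydrochloride, NO.Cl
Why: Oxime formation by condensation at the aldehyde is much faster than conjugate addition to the acrylate under pyridine buffering and is compatible with the silyl ether.

Step 10
Reactants: 13 (2R,8S)-9-(hydroxyimino)-8-(triethylsilyloxy)nonan-2-yl prop-2-enoate
Product: 15 (4R,10S)-4-methyl-10-(triethylsilyloxy)-3,13-dioxa-12-azabicyclo[9.2.1]tetradec-11-en-2-one (C1 epimers; the isoxazoline-bridged twelve-membered lactone), via nitrile oxide 14 (not isolated)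
Conditions: aq. NaOCl, CH2Cl2, 0 °C → rt, syringe-pump addition of 13 (final 0.002 M)
Reagents that add atoms: none
Why: Hypochlorite dehydrogenates the aldoxime to the nitrile oxide, which at high dilution undergoes intramolecular Huisgen 1,3-dipolar cycloaddition to the acrylate with the normal regiochemistry (carbon to the terminal CH2, oxygen to the α-carbon), closing the lactone and the isoxazoline at once; the new centre at macrolide C2 forms as a mixture that step 12 erases.

Step 11
Reactants: 15 (4R,10S)-4-methyl-10-(triethylsilyloxy)-3,13-dioxa-12-azabicyclo[9.2.1]tetradec-11-en-2-one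
Product: 17 (6S,12R)-3-hydroxy-12-methyl-6-(triethylsilyloxy)oxacyclododecane-2,5-dione (C3 epimers), via hydroxy imine 16 (not isolated)
Conditions: H2 (1 atm), Raney Ni, B(OH)3, MeOH/H2O (5:1), rt
Reagents that add atoms: water, O
Why: Hydrogenolysis of the weak N–O bond gives the β-hydroxy imine, which the boric acid buffer hydrolyses in the flask to the β-hydroxy ketone (isoxazoline as masked aldol) without reducing the ketone or lactone.

Step 12
Reactants: 17 (6S,12R)-3-hydroxy-12-methyl-6-(triethylsilyloxy)oxacyclododecane-2,5-dione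
Product: 19 (3E,6S,12R)-12-methyl-6-(triethylsilyloxy)oxacyclododec-3-ene-2,5-dione, via mesylate 18 (not isolated)
Conditions: MsCl, Et3N, CH2Cl2, 0 °C → rt
Reagents that add atoms: none
Why: Mesylation of the C2 hydroxyl followed by E1cB elimination through the C4 ketone enolate gives the conjugated E-enone from both C2 epimers, with brief cold exposure to Et3N so that C5 is not epimerised.

Step 13
Reactants: 19 (3E,6S,12R)-12-methyl-6-(triethylsilyloxy)oxacyclododec-3-ene-2,5-dione
Product: 20 (3E,6S,12R)-6-hydroxy-12-methyloxacyclododec-3-ene-2,5-dione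
Conditions: 48% aq. HF, MeCN, 0 °C
Reagents that add atoms: none
Why: Fluoride-driven desilylation under acidic, non-nucleophilic conditions frees the C5 hydroxyl without adding to the electrophilic enone or opening the lactone.

Step 14
Reactants: 20 (3E,6S,12R)-6-hydroxy-12-methyloxacyclododec-3-ene-2,5-dione (2 equiv)
Product: 22 thiocladospolide F = (3S,3'S,6S,6'S,12R,12'R)-3,3'-sulfanediylbis(6-hydroxy-12-methyloxacyclododecane-2,5-dione), via thiol 21 (not isolated)
Conditions: H2S (0.5 equiv, 0.8 M in THF), Et3N (0.1 equiv), THF, 0 °C → rt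
Reagents that add atoms: hydrogen sulfide, S
Why: In this double thia-Michael addition, hydrosulfide adds at C2 (β to the more activating C4 ketone) and the resulting thiolate adds to a second enone; each new C2 centre is set by the macrocycle (peripheral attack on the conformation fixed by C5 and C11), and reversibility under amine catalysis lets the mixture relax toward the expected (2S,2'S) sulfide — this selectivity is an expectation, not a certainty.

**Compound list**
1 | (S)-2-(2,2-dimethyl-1,3-dioxolan-4-yl)ethan-1-ol | OCC[C@H]1COC(C)(C)O1 | starting material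
2 | (S)-4-(2-iodoethyl)-2,2-dimethyl-1,3-dioxolane | ICC[C@H]1COC(C)(C)O1 | intermediate
3 | (R)-2-methyloxirane | C[C@@H]1CO1 | starting material
4 | (R)-pent-4-yn-2-ol | C[C@@H](O)CC#C | intermediate
5 | C,O-dilithio derivative of (R)-pent-4-yn-2-ol | C[C@@H](O[Li])CC#C[Li] | intermediate
6 | (2R)-7-[(4S)-2,2-dimethyl-1,3-dioxolan-4-yl]hept-4-yn-2-ol | C[C@@H](O)CC#CCC[C@H]1COC(C)(C)O1 | intermediate
7 | (2R)-7-[(4S)-2,2-dimethyl-1,3-dioxolan-4-yl]heptan-2-ol | C[C@@H](O)CCCCC[C@H]1COC(C)(C)O1 | intermediate
8 | (2R)-7-[(4S)-2,2-dimethyl-1,3-dioxolan-4-yl]heptan-2-yl prop-2-enoate | C[C@@H](OC(=O)C=C)CCCCC[C@H]1COC(C)(C)O1 | intermediate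
9 | (2R,8S)-8,9-dihydroxynonan-2-yl prop-2-enoate | C[C@@H](OC(=O)C=C)CCCCC[C@H](O)CO | intermediate
10 | (2R,8S)-8,9-bis(triethylsilyloxy)nonan-2-yl prop-2-enoate | C[C@@H](OC(=O)C=C)CCCCC[C@H](O[Si](CC)(CC)CC)CO[Si](CC)(CC)CC | intermediate
11 | {[(2S,8R)-8-(acryloyloxy)-2-(triethylsilyloxy)nonyl]oxy}dimethylsulfonium chloride | C[C@@H](OC(=O)C=C)CCCCC[C@H](O[Si](CC)(CC)CC)CO[S+](C)C.[Cl-] | intermediate
12 | (2R,8S)-9-oxo-8-(triethylsilyloxy)nonan-2-yl prop-2-enoate | C[C@@H](OC(=O)C=C)CCCCC[C@H](O[Si](CC)(CC)CC)C=O | intermediate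
13 | (2R,8S)-9-(hydroxyimino)-8-(triethylsilyloxy)nonan-2-yl prop-2-enoate (E/Z mixture) | C[C@@H](OC(=O)C=C)CCCCC[C@H](O[Si](CC)(CC)CC)C=NO | intermediate
14 | (2S,8R)-8-(acryloyloxy)-2-(triethylsilyloxy)nonanenitrile N-oxide | C[C@@H](OC(=O)C=C)CCCCC[C@H](O[Si](CC)(CC)CC)C#[N+][O-] | intermediate
15 | (4R,10S)-4-methyl-10-(triethylsilyloxy)-3,13-dioxa-12-azabicyclo[9.2.1]tetradec-11-en-2-one (C1 epimers) | C[C@@H]1CCCCC[C@H](O[Si](CC)(CC)CC)C2=NOC(C2)C(=O)O1 | intermediate
16 | (6S,12R)-3-hydroxy-5-imino-12-methyl-6-(triethylsilyloxy)oxacyclododecan-2-one (C3 epimers) | C[C@@H]1CCCCC[C@H](O[Si](CC)(CC)CC)C(=N)CC(O)C(=O)O1 | intermediate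
17 | (6S,12R)-3-hydroxy-12-methyl-6-(triethylsilyloxy)oxacyclododecane-2,5-dione (C3 epimers) | C[C@@H]1CCCCC[C@H](O[Si](CC)(CC)CC)C(=O)CC(O)C(=O)O1 | intermediate
18 | (6S,12R)-12-methyl-2,5-dioxo-6-(triethylsilyloxy)oxacyclododecan-3-yl methanesulfonate (C3 epimers) | C[C@@H]1CCCCC[C@H](O[Si](CC)(CC)CC)C(=O)CC(OS(C)(=O)=O)C(=O)O1 | intermediate
19 | (3E,6S,12R)-12-methyl-6-(triethylsilyloxy)oxacyclododec-3-ene-2,5-dione | C[C@@H]1CCCCC[C@H](O[Si](CC)(CC)CC)C(=O)/C=C/C(=O)O1 | intermediate
20 | (3E,6S,12R)-6-hydroxy-12-methyloxacyclododec-3-ene-2,5-dione | C[C@@H]1CCCCC[C@H](O)C(=O)/C=C/C(=O)O1 | intermediate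
21 | (3S,6S,12R)-6-hydroxy-12-methyl-3-sulfanyloxacyclododecane-2,5-dione | C[C@@H]1CCCCC[C@H](O)C(=O)C[C@H](S)C(=O)O1 | intermediate
22 | thiocladospolide F, (3S,3'S,6S,6'S,12R,12'R)-3,3'-sulfanediylbis(6-hydroxy-12-methyloxacyclododecane-2,5-dione) | C[C@@H]1CCCCC[C@H](O)C(=O)C[C@H](S[C@H]2CC(=O)[C@@H](O)CCCCC[C@@H](C)OC2=O)C(=O)O1 | target

**Step count**
Total: 14 steps. Longest linear sequence: 13 steps (from 1 through steps 1, 3–14, or equally from 3 through steps 2–14).

**Three steps most likely to fail, with fallbacks**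

Step 10 (macrocyclising nitrile oxide cycloaddition). The risk is furoxan dimers or oligomers outcompeting closure of the twelve-membered ring. The fallback sets out from aldehyde 12. Addition of CH2=CHMgBr (THF, −78 °C, where the aldehyde reacts before the acrylate) gives the allylic alcohol (2R,8S)-9-hydroxy-8-(triethylsilyloxy)undec-10-en-2-yl prop-2-enoate F1 as C9 epimers. Ring-closing metathesis with the second-generation Grubbs catalyst RuCl2(=CHPh)(PCy3)(H2IMes) (CH2Cl2, 0.001 M, reflux) closes the lactone to (3E,6S,12R)-5-hydroxy-12-methyl-6-(triethylsilyloxy)oxacyclododec-3-en-2-one F2. Oxidation of the allylic alcohol (Dess–Martin periodinane, NaHCO3, CH2Cl2) converges both epimers and comes back to the route at enone 19.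

Step 14 (double thia-Michael). The risk is a mixture of C2 diastereomers (S,S / R,S / R,R) or base-induced translactonisation of the free hydroxy ketone. The fallback sets out from enone 20 and makes the two C–S bonds one at a time. Conjugate addition of thioacetic acid (1.1 equiv, cat. Et3N, CH2Cl2, 0 °C) gives (3S,6S,12R)-3-(acetylsulfanyl)-6-hydroxy-12-methyloxacyclododecane-2,5-dione F3, which is separated from its C3 epimer by chromatography. The unwanted epimer can be returned to 20 by base-induced retro-Michael. S-Deacetylation with NaSMe (1.0 equiv, MeOH/THF, −20 °C, then AcOH) comes back to the route at thiol 21, now isolated as a single diastereomer. Thiol 21 is then added to one further equivalent of 20 (cat. Et3N, THF, 0 °C) to give 22, so only one new stereocentre is formed in the coupling.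

Step 8 (oxidative removal of the primary silyl ether). The risk is incomplete primary/secondary discrimination or epimerisation of the α-silyloxy aldehyde. The fallback sets out from bis-silyl ether 10 and separates deprotection from oxidation. Selective cleavage of the primary triethylsilyl ether (HF·pyridine, pyridine, THF, 0 °C) gives (2R,8S)-9-hydroxy-8-(triethylsilyloxy)nonan-2-yl prop-2-enoate F4. A neutral oxidation (Dess–Martin periodinane, NaHCO3, CH2Cl2, 0 °C) then comes back to the route at aldehyde 12.

**Further compounds**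
F1 | step 10 | (2R,8S)-9-hydroxy-8-(triethylsilyloxy)undec-10-en-2-yl prop-2-enoate (C9 epimers) | C[C@@H](OC(=O)C=C)CCCCC[C@H](O[Si](CC)(CC)CC)C(O)C=C
F2 | step 10 | (3E,6S,12R)-5-hydroxy-12-methyl-6-(triethylsilyloxy)oxacyclododec-3-en-2-one (C5 epimers) | C[C@@H]1CCCCC[C@H](O[Si](CC)(CC)CC)C(O)/C=C/C(=O)O1
F3 | step 14 | (3S,6S,12R)-3-(acetylsulfanyl)-6-hydroxy-12-methyloxacyclododecane-2,5-dione | C[C@@H]1CCCCC[C@H](O)C(=O)C[C@H](SC(C)=O)C(=O)O1
F4 | step 8 | (2R,8S)-9-hydroxy-8-(triethylsilyloxy)nonan-2-yl prop-2-enoate | C[C@@H](OC(=O)C=C)CCCCC[C@H](O[Si](CC)(CC)CC)CO
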